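## Retrosynthetic overview

1. The isopropenyl ketone (C2′=O, C3′=CH2) is traced back to a prenyl alkene, C2′=C3′(CH3)2. It is made last, by Schenck ene oxygenation and dehydration of the (S)-8-(1-isovaleryloxy-3-methylbut-2-enyl)coumarin. The acidic C1′–H next to a ketone therefore exists only in the final flask.
2. The C8–C1′ bond is cut into three components joined in one pot: 8-zincated 6,7-dimethoxycoumarin, prenal and isovaleryl chloride. An enantioconvergent nickel/pybox Negishi arylation joins them and also sets C1′.
3. Enabling feature: C1′ carries the ester oxygen and lies between C8 of the benzene ring and the C2′–C3′(CH3)2 end of an intact C5 chain. It is therefore the carbonyl carbon of prenal in disguise, and its acyl chloride adduct gives an O-substituted allyl radical. The gem-dimethyl carbon C3′ blocks γ-attack and removes any alkene geometry.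
4. C8–Zn comes from C8–I, which comes from C8–H of scopoletin. C8 is the only free position ortho to the 7-OH, because C6 bears OMe.
5. Rings: none is formed or broken. The benzene ring and the pyran-2-one ring of the 2H-chromen-2-one are bought together in scopoletin.

Key step: step 3

Assumption: precedent does not predict the sense of induction of the pybox–nickel catalyst for this new electrophile class. The ligand antipode that delivers the (S)-configured coupling product is therefore fixed in a pilot run; both antipodes are accessible.

## Route

Step 1
Reactants: 1 scopoletin (7-hydroxy-6-methoxy-2H-chromen-2-one)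
Product: 2 7-hydroxy-8-iodo-6-methoxy-2H-chromen-2-one
Conditions: I2, KI, 20 % aq NH3, 0 °C → rt; then dil. H2SO4
Reagents that add atoms: iodine, II
Why: Electrophilic aromatic iodination of the phenoxide should take place at C8, the only free position ortho to the 7-oxygen (C6 bears OMe and the para position is the ring fusion), and any lactone opened by the base recloses on acidification.

Step 2
Reactants: 2 7-hydroxy-8-iodo-6-methoxy-2H-chromen-2-one
Product: 3 8-iodo-6,7-dimethoxy-2H-chromen-2-one
Conditions: MeI, K2CO3, DMF, rt
Reagents that add atoms: iodomethane, CI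
Why: Williamson O-methylation (SN2 on MeI) of the acidic 7-OH under carbonate conditions leaves the lactone and the aryl iodide untouched and removes the only proton that would quench an organozinc reagent.

Step 3
Reactants: 3 8-iodo-6,7-dimethoxy-2H-chromen-2-one; 4 3-methylbut-2-enal (prenal); 5 3-methylbutanoyl chloride (isovaleryl chloride)
Product: 9 (S)-1-(6,7-dimethoxy-2-oxo-2H-chromen-8-yl)-3-methylbut-2-en-1-yl 3-methylbutanoate, via arylzinc iodide 6 (not isolated), via racemic 1-chloroallyl ester 7 (not isolated), via 3-chloro enol ester isomer 8 (not isolated)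
Conditions: (a) 3, Zn dust, LiCl, THF, 40 °C; (b) 4 (slight excess), 5, ZnCl2 (1 mol %), neat, 0 °C → rt, then DME; (c) to b: NiCl2·glyme (10 mol %), 2,6-bis[4-(2-phenylethyl)-4,5-dihydrooxazol-2-yl]pyridine (one antipode, 13 mol %), then solution a, DME/THF, −20 °C; aq NH4Cl/EDTA; Et3N-deactivated SiO2
Reagents that add atoms: none
Why: Proposed new method: the ZnCl2-catalysed addition of 5 across the C=O of 4 should give the chloro esters 7 and 8 as a mixture of enantiomers, allylic regioisomers and E/Z isomers, a (pybox)Ni(I) species abstracts chlorine from each of them to give one and the same planar 1-acyloxy-3,3-dimethylallyl radical, this radical is captured by the (pybox)Ni(II)–aryl complex formed from 6 by transmetalation, and reductive elimination from Ni(III) forms the C8–C1′ bond and returns Ni(I). The closest known reaction types are the enantioconvergent nickel/pybox Negishi couplings of racemic secondary allylic chlorides (alkylzinc) and of racemic propargylic halides and α-bromo ketones (arylzinc) and the enantioconvergent nickel-catalysed alkylation of racemic α-haloalkyl esters made in the same pot from an aldehyde and an acyl halide, and new is only the union of an arylzinc reagent with an allylic α-chloroalkyl ester. No ring is closed. The only new stereocenter, C1′, is controlled by the C2-symmetric pybox ligand on nickel in the radical capture and reductive elimination, not by the configuration or constitution of the chloride, so that the whole isomer mixture is funnelled into (S)-9. The step needs α- over γ-arylation, which the gem-dimethyl terminus C3′ secures (γ-attack would build a quaternary carbon next to a doubly ortho-substituted aryl group, and the same terminus leaves no alkene geometry to control), and it needs chemoselectivity, which is secured by the low nucleophilicity of an arylzinc iodide toward lactone, C3=C4 enoate, excess enal and ester at −20 °C, by LiCl that tames the Lewis acidity of the zinc salts, and by complete consumption of 5 before nickel is added so that no aryl ketone can form. The C1′–O bond of 9 is not open to halogen-atom abstraction, so that a second arylation or racemisation of the product should not compete.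

Step 4
Reactants: 9 (S)-1-(6,7-dimethoxy-2-oxo-2H-chromen-8-yl)-3-methylbut-2-en-1-yl 3-methylbutanoate
Product: 12 (R)-1-(6,7-dimethoxy-2-oxo-2H-chromen-8-yl)-3-methyl-2-oxobut-3-en-1-yl 3-methylbutanoate (target CNP0283239.1), via allylic hydroperoxide 10 (not isolated), via allylic peracetate 11 (not isolated)
Conditions: O2, tetraphenylporphyrin (1 mol %), visible-light LED (λ > 450 nm), CH2Cl2, 0 °C; then Ac2O, pyridine, 0 °C
Reagents that add atoms: dioxygen, O=O
Why: Schenck ene reaction followed by Kornblum–DeLaMare-type dehydration: singlet oxygen attacks the only electron-rich alkene (C2′=C3′), takes hydrogen from a C3′ methyl group because C1′–H is held in the alkene plane by A1,3 strain and is deactivated by the acyloxy group, and places OOH on C2′, after which pyridine removes C2′–H from the peracetate to give the isopropenyl ketone, so that both C2′ epimers converge, while C1′ is not touched (its descriptor changes from S to R only through CIP priorities) and meets no base stronger than pyridine.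

## Compound list

1 | scopoletin (7-hydroxy-6-methoxy-2H-chromen-2-one) | COc1cc2ccc(=O)oc2cc1O | starting material
2 | 7-hydroxy-8-iodo-6-methoxy-2H-chromen-2-one | COc1cc2ccc(=O)oc2c(I)c1O | intermediate
3 | 8-iodo-6,7-dimethoxy-2H-chromen-2-one | COc1cc2ccc(=O)oc2c(I)c1OC | intermediate
4 | 3-methylbut-2-enal (prenal) | CC(C)=CC=O | starting material
5 | 3-methylbutanoyl chloride (isovaleryl chloride) | CC(C)CC(=O)Cl | starting material
6 | (6,7-dimethoxy-2-oxo-2H-chromen-8-yl)zinc iodide (LiCl complex in THF) | COc1cc2ccc(=O)oc2c([Zn]I)c1OC | intermediate
7 | rac-1-chloro-3-methylbut-2-en-1-yl 3-methylbutanoate | CC(C)=CC(Cl)OC(=O)CC(C)C | intermediate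
8 | 3-chloro-3-methylbut-1-en-1-yl 3-methylbutanoate (E/Z mixture, allylic isomer of 7) | CC(C)(Cl)C=COC(=O)CC(C)C | intermediate
9 | (S)-1-(6,7-dimethoxy-2-oxo-2H-chromen-8-yl)-3-methylbut-2-en-1-yl 3-methylbutanoate | CC(C)=C[C@H](OC(=O)CC(C)C)c1c(OC)c(OC)cc2ccc(=O)oc12 | intermediate
10 | (1R)-1-(6,7-dimethoxy-2-oxo-2H-chromen-8-yl)-2-hydroperoxy-3-methylbut-3-en-1-yl 3-methylbutanoate (both C2′ epimers) | C=C(C)C(OO)[C@H](OC(=O)CC(C)C)c1c(OC)c(OC)cc2ccc(=O)oc12 | intermediate
11 | (1R)-2-(acetylperoxy)-1-(6,7-dimethoxy-2-oxo-2H-chromen-8-yl)-3-methylbut-3-en-1-yl 3-methylbutanoate (both C2′ epimers) | C=C(C)C(OOC(C)=O)[C@H](OC(=O)CC(C)C)c1c(OC)c(OC)cc2ccc(=O)oc12 | intermediate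
12 | (R)-1-(6,7-dimethoxy-2-oxo-2H-chromen-8-yl)-3-methyl-2-oxobut-3-en-1-yl 3-methylbutanoate | C=C(C)C(=O)[C@H](OC(=O)CC(C)C)c1c(OC)c(OC)cc2ccc(=O)oc12 | target

## Step count and risks

Total step count: 4.
Longest linear sequence: 4 (1 → 2 → 3 → 9 → 12). Compounds 4 and 5 enter as bought.

**Risk 1, step 3 (labelled step).**
- Transmetalation and radical capture at a nickel–aryl unit with two ortho oxygen substituents may be slow. Radical dimerisation, loss of HCl from the chloro esters or protodezincation could then take over.
- Zinc-salt-induced ionisation of the chloro esters may open an uncatalysed, racemic arylation.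
- Facial selectivity for an O-substituted allyl radical may be poor.

The fallback uses known chemistry and replaces the radical cross-coupling by a polar, catalytic asymmetric 1,2-addition. It sets out from 3 and comes back at 9. Iodine–zinc exchange on 3 (Et2Zn, Li(acac), NMP, 0 °C) should give the aryl(ethyl)zinc reagent F1. F1 is added to 4 in the presence of a chiral 3,3′-bis(morpholinomethyl)-H8-BINOL ligand (THF, 0 °C → rt). This is a catalytic enantioselective arylzinc addition to an aldehyde and should give (S)-8-(1-hydroxy-3-methylbut-2-enyl)-6,7-dimethoxycoumarin F2. Esterification with isovaleric anhydride (DMAP cat., pyridine, CH2Cl2, 0 °C) should then give 9.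

**Risk 2, step 4.**
- Hydrogen abstraction from C1′–H instead of a methyl group would mean poor ene regioselectivity.
- The doubly activated allylic/benzylic ester 9 may ionise or transpose before it is oxidised.
- Configuration at C1′ may be lost during the base-induced elimination.

The fallback avoids both singlet oxygen and base. It sets out from 9 and comes back at 12. Citric-acid-buffered Upjohn dihydroxylation (OsO4 cat., NMO, acetone/H2O) of the electron-rich C2′=C3′ alkene should give the (1R)-2,3-diol F3 as an epimer mixture at C2′. IBX (DMSO, rt) should oxidise only the secondary alcohol, without glycol cleavage, to the (R)-3-hydroxy-3-methyl-2-oxobutyl ester F4. Syn-elimination of the tertiary alcohol with the Burgess reagent (toluene, 50 °C) can only run toward a methyl group and should give 12.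

**Risk 3, step 1.**
- Over-iodination may occur.
- Iodine may be lost again on acidification.
- Ammonia may damage the lactone.

The fallback installs the halogen through an irreversible and self-limiting substitution. It sets out from 1 and comes back at 3. Nitration (HNO3, AcOH, 0–10 °C) should stop after one substitution and give 8-nitroscopoletin F5. O-methylation (MeI, K2CO3, DMF) should give 6,7-dimethoxy-8-nitrocoumarin F6. Fe/NH4Cl (EtOH/H2O, 70 °C) should reduce the nitro group without touching C3=C4 and give 8-amino-6,7-dimethoxycoumarin F7. Diazotisation (NaNO2, aq H2SO4, 0 °C) leads to the diazonium hydrogen sulfate F8. Treatment with KI (Sandmeyer-type iodination) should then give 3.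

## Further compounds

F1 | step 3 | (6,7-dimethoxy-2-oxo-2H-chromen-8-yl)(ethyl)zinc | CC[Zn]c1c(OC)c(OC)cc2ccc(=O)oc12
F2 | step 3 | (S)-8-(1-hydroxy-3-methylbut-2-en-1-yl)-6,7-dimethoxy-2H-chromen-2-one | CC(C)=C[C@H](O)c1c(OC)c(OC)cc2ccc(=O)oc12
F3 | step 4 | (1R)-1-(6,7-dimethoxy-2-oxo-2H-chromen-8-yl)-2,3-dihydroxy-3-methylbutyl 3-methylbutanoate (both C2′ epimers) | CC(C)(O)C(O)[C@H](OC(=O)CC(C)C)c1c(OC)c(OC)cc2ccc(=O)oc12
F4 | step 4 | (R)-1-(6,7-dimethoxy-2-oxo-2H-chromen-8-yl)-3-hydroxy-3-methyl-2-oxobutyl 3-methylbutanoate | CC(C)(O)C(=O)[C@H](OC(=O)CC(C)C)c1c(OC)c(OC)cc2ccc(=O)oc12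
F5 | step 1 | 7-hydroxy-6-methoxy-8-nitro-2H-chromen-2-one | COc1cc2ccc(=O)oc2c([N+](=O)[O-])c1O
F6 | step 1 | 6,7-dimethoxy-8-nitro-2H-chromen-2-one | COc1cc2ccc(=O)oc2c([N+](=O)[O-])c1OC
F7 | step 1 | 8-amino-6,7-dimethoxy-2H-chromen-2-one | COc1cc2ccc(=O)oc2c(N)c1OC
F8 | step 1 | 6,7-dimethoxy-2-oxo-2H-chromene-8-diazonium hydrogen sulfate | COc1cc2ccc(=O)oc2c([N+]#N)c1OC.OS(=O)(=O)[O-]
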